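## Structural features

The target is a verticillane-type bicyclo[9.3.1]pentadecane. Ring A (C1–C14–C13–C12–C11–C15) is six-membered, and the nine-carbon chain C2–C10 bridges C1 and C11, which flank the quaternary C15, so that a 12-membered ring results. Ring A carries the C13 ketone and the exocyclic C12=C18 methylene (together an α-methylene ketone) and the gem-dimethyl carbon C15. The bridge carries two trans trisubstituted oxiranes, C3–C4 and C7–C8 (both S,S, each the image of an (E)-alkene), and the acetoxy carbon C10 (R). C10 stands next to the bridgehead C11 (R), and the other bridgehead C1 (R) is cis to it. Fragile groups are the α-methylene ketone (Michael acceptor), the two epoxides (acid, transannular opening), the acetate (base, hydride) and any C10 ketone precursor (epimerisable at C11, β,γ-unsaturated). The real difficulty lies in closing the 12-membered ring onto a cis-1,3-disubstituted cyclohexane beside a quaternary carbon, in fixing C10 and four epoxide carbons on a flexible ring, and in obtaining ring A with C1 and C11 in absolute form. The key step exploits that ring A is a 4,4-dimethylcyclohexanone whose β-carbons C11 and C1 flank C15: C12–C13–C14 with C18 is an acetoacetate unit and C11–C15–C1 a bis-acceptor, so two conjugate additions build ring A with both arms (C10 as CH2NO2, C2–C3 as an acetate arm) in place.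

## Logic of the disconnections

33 to 32: the four C–O bonds of the two oxiranes are cut. The epoxides are the most acid-labile groups and are therefore put in last; this removes four stereocentres at once. The forward step must attack the outer face of both (E)-alkenes and leave the electron-poor enone alone.

32 to 28 (through 31, 30, 29): the C12=C18 π bond and the C13 carbonyl are traced back to a C13/C18 1,3-diol, masked as a cis-fused acetonide. The α-methylene ketone would not survive hydrides, ylides or nucleophiles, whereas the acetonide does. The forward steps need selective sulfonylation of the primary hydroxyl, an oxidation that spares the acetate, and a clean β-elimination.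

28 to 26 (through 27): the C6–C7 bond is cut. It is the one bridge bond that joins sp3 to sp2 carbon and can be made with retention of alkene geometry, so both (E)-alkenes are fixed before the ring is closed. The macrocycle opens to a ring-A compound with two arms. The forward step needs selective hydroboration of the terminal alkene of a diene, high dilution and tolerance of the acetate.

26 to 21 (through 25, 23; partners 24, 22): the C5=C6 and C3=C4 double bonds are cut. A stabilised ylide gives the (E)-trisubstituted C3=C4 alkene with its methyl group and C5 in one step, and a methylene ylide adds C6. The forward steps must tolerate a free secondary hydroxyl.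

21 to 14 plus 17 (through 20, 19, 18): the C10 carbinol is traced to a ketone and this to a secondary nitro group, and the C9–C10 bond is cut. The nitro group that served the annulation is used a second time as a carbanion-stabilising group and then becomes the C10 oxygen. The C7–C9 unit arrives with its (E)-alkenyl bromide. The forward steps need mono-C-allylation with the C–Br bond intact, a Nef reaction that does not epimerise C11, and a reagent-controlled reduction.

17 to 15 (through 16): the C8–CH3 and C7–Br bonds are cut. A syn carbometalation of an alkyne fixes the (E) geometry from a three-carbon starting material.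

14 to 11 (through 13, 12): functional-group changes only. The ketone and both esters are reduced together and the 1,3-diol is tied up, which leaves the C3 hydroxyl free; the two esters therefore never need to be told apart. The forward step needs a cis-selective reduction at C13, so that the acetonide is cis-fused and ring A stays conformationally mobile.

11 to 8 plus 9 (through 10): the C11–C12 and C1–C14 bonds are cut. This takes ring A apart into two achiral pieces and removes three stereocentres. The structures of 8, 9 and 11 were checked against the target and need no correction: in 11 the arms are cis and C1 and C11 have the spatial sense of the target (their labels read S in 11 only because neighbours change rank). The weak point is the second addition: C12–H and C10–H are more acidic than C14–H, so equilibration cannot reach the methyl-side enolate. The precursors are kept unchanged and the closure is run on the fully deprotonated polyanion.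

8 to 1, 2 and 5 (through 7, 6, 4, 3): the C10=C11 and C1=C2 double bonds are cut (nitroaldol/dehydration and Wittig). Because C15 is quaternary, neither acceptor can be enolised on the way.

## Other disconnections considered

Alternative 1: The cut is the C10–C11 bond, with the ring alkene moving to C12=C18. In the forward step BF3·OEt2 would activate the aldehyde of the open-chain stannane A2, and C11 of the allylstannane would attack it (SE2') to give the bicyclic alcohol A1. In its favour, one step would form the ring, the C10 oxygen and the exocyclic methylene, C10 would never be a ketone, and A1 lies four operations from the target; on closeness of the cyclisation product to the target and on length of the endgame it is better than the chosen plan. Against it here, C10 and C11 would both be set in the ring closure, by attack of a carbon next to the quaternary C15, with no independent control; the Lewis acid excludes epoxides before closure; and ring A of A2, with C1, C13 and the whole (E,E)-chain, needs a separate asymmetric synthesis. On structure, the chosen plan gets ring A with C1 and C11 from two commercial pieces in one catalytic step. On mechanism, the chosen plan fixes C11 before and C10 by a reagent after ring A is made, whereas here both depend on the facial preference of one macrocyclic transition state; it would be the equal of the chosen plan only if that preference is high. On step economy, the short endgame is offset by the longer way to A2.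

Alternative 2: The cut is the C2–C3 bond. In the forward step 9-BBN would add to the exocyclic C1=C2 alkene of the iodide A4 (hydrogen to C1), and Pd(dppf)Cl2 with Cs2CO3 and AsPh3 would couple the C2 borane with the C3 iodide to give A3. In its favour, the ring closure is a B-alkyl Suzuki–Miyaura coupling, the same reaction type as in the chosen plan, so on the ring-closing event the two are equal. The C7–C8 epoxide would be set on an open chain, where reagent control is dependable; on this epoxide the alternative is better. Against it here, C1 would arise from hydroboration of a 1,1-disubstituted alkene beside C15, so the cis bridge depends on the face selectivity of the borane; ring A with C10, C11, C12 and C13 needs its own stereocontrolled synthesis; and the endgame from A3 (ether cleavage, elimination to the methylene, desilylation, oxidation, second epoxidation) runs with one epoxide exposed. On structure, the chosen plan makes C1 together with ring A under control of C11. On mechanism, the two are equal at the ring closure. On step economy, the chosen plan is shorter after the ring is closed.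

Alternative 3: The cut is the C7–C8 bond, taken as an alkyne. In the forward step Mo(≡CC6H4OMe-4)(OSiPh3)3 would metathesise the two methyl-capped alkynes of the diyne A6 to the cycloalkyne A5, with loss of but-2-yne. In its favour, ring-closing alkyne metathesis is dependable for 12-membered rings, tolerates epoxide, acetate and silyl ether, and puts no alkene geometry at stake; on reliability of the ring-closing event it is the equal of the chosen plan and probably better. The C3–C4 epoxide would also be set before closure. Against it here, A5 lacks the C8 methyl group: a trans-hydrostannation would have to place tin at C8 and not at C7, a choice normally steered by a free neighbouring hydroxyl, which the C10 acetate does not offer, and a methyl-for-tin exchange must follow. On structure, the chosen plan brings the C8 methyl and the (E) geometry in from a carbometalation before any coupling. On mechanism, the alternative trades a geometry-retentive coupling for a regiochemical question after closure. On step economy, two alkyne arms and an enantiopure ring A must be made separately and two steps follow the closure, so it would be longer.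

Key step: step 4

Assumption: atoms carry the numbering of the target throughout (C18 is the exocyclic methylene carbon); at centres that are erased later (C12 and C13 of ring A, C10 of 18) the expected major epimer is drawn and the minor one would follow the same steps.

## Route

Step 1
Reactants: 1 3-hydroxy-2,2-dimethylpropanal; 2 methyl (triphenylphosphoranylidene)acetate
Product: 3 methyl (E)-5-hydroxy-4,4-dimethylpent-2-enoate
Conditions: CH2Cl2, rt → 40 °C
Reagents that add atoms: none
Why: Wittig olefination with a stabilised ylide should give the (E)-enoate and forms C1=C2; the aldehyde has no α-hydrogen and cannot self-condense.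

Step 2
Reactants: 3 methyl (E)-5-hydroxy-4,4-dimethylpent-2-enoate
Product: 4 methyl (E)-4,4-dimethyl-5-oxopent-2-enoate
Conditions: TEMPO (10 mol%), PhI(OAc)2, CH2Cl2, rt
Reagents that add atoms: none
Why: Nitroxyl-catalysed oxidation of a primary alcohol; the aldehyde formed has no α-hydrogen, so neither enolisation nor over-oxidation is expected.

Step 3
Reactants: 4 methyl (E)-4,4-dimethyl-5-oxopent-2-enoate; 5 nitromethane
Product: 8 methyl (2E,5E)-4,4-dimethyl-6-nitrohexa-2,5-dienoate, via nitro alcohol 6 (not isolated), via nitro mesylate 7 (not isolated)
Conditions: MeNO2 (5 equiv), Et3N (cat.), THF, rt; evaporate; then MsCl, Et3N, CH2Cl2, 0 °C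
Reagents that add atoms: none
Why: Henry reaction followed by mesylation and E1cB elimination should give the thermodynamic (E)-nitroalkene and forms C10=C11; the hindered enoate does not compete for nitromethane under amine catalysis.

Step 4
Reactants: 8 methyl (2E,5E)-4,4-dimethyl-6-nitrohexa-2,5-dienoate; 9 methyl acetoacetate
Product: 11 methyl (1S,4S,6S)-4-(2-methoxy-2-oxoethyl)-5,5-dimethyl-6-(nitromethyl)-2-oxocyclohexane-1-carboxylate, via Michael adduct 10 (not isolated)
Conditions: 1-[3,5-bis(trifluoromethyl)phenyl]-3-[(1S,2S)-2-(dimethylamino)cyclohexyl]thiourea (10 mol%), 9 (1.0 equiv), toluene, rt; then THF, LiN(iPr)2 (3.5 equiv), −78 → −20 °C; AcOH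
Reagents that add atoms: none
Why: Stage one is a bifunctional aminothiourea-catalysed nitro-Michael addition: the dimethylamino group deprotonates 9, the thiourea holds the nitro group of 8 by two hydrogen bonds, and C12 adds to C11 (closest known reaction type: aminothiourea-catalysed addition of β-keto esters and malonates to nitroalkenes). C11 is set by the catalyst; the (1S,2S) enantiomer is chosen because the accepted model for this catalyst class delivers the nucleophile to the face that corresponds to (S) at C11 of 10 when C15 takes the place of the usual aryl group, and the (1R,2R) catalyst would be taken if this hindered alkyl case should respond in the opposite sense. In stage two LiN(iPr)2 removes C12–H, one C10–H and then a C14–H, giving the nitronate of the β-keto ester dianion, which like such dianions reacts at its terminal carbon C14 (closest known type: γ-alkylation and γ-conjugate addition of acetoacetate dianions). Ring A closes by a 6-(enolendo)-exo-trig conjugate addition of C14 to C1, helped by the gem-dimethyl (Thorpe–Ingold) effect of C15; attack by C12 or C10 would need a four-membered ring and 1,2-attack at C3 an eight-membered ring, so the substrate itself enforces site selectivity and 1,4-addition. C1 is controlled by C11: allylic 1,3-strain with the planar ester enolate at C12 turns the nitronate arm away from the face on which C1 approaches, C2 points outward, and the two arms should end cis, which is also the diequatorial, thermodynamically preferred arrangement. C12 is set on protonation and equilibrates through the enol to the equatorial ester; it is erased later. The quaternary C15 blocks γ-deprotonation of 8 by the amine and by the amide base, and the low temperature of the irreversible closure leaves no time for retro-Michael cleavage of the C11–C12 bond, so the enantiomeric purity of stage one should be kept. One equivalent of 9 is used so that no free acetoacetate dianion is present in stage two.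

Step 5
Reactants: 11 ring-A keto diester
Product: 13 ring-A nitro triol (C13–OH cis to C18H2OH; arms at C1 and C11 cis to each other and trans to C18), via hydroxy diester 12 (not isolated)
Conditions: Zn(BH4)2, Et2O, −20 → 0 °C; then LiBH4, MeOH, THF, 0 °C → rt
Reagents that add atoms: none
Why: Chelation-controlled hydride reduction of the β-keto ester should deliver hydride anti to the ring branch at C12 and give the cis hydroxy ester (axial C13–OH); LiBH4 then reduces both esters and leaves the aliphatic nitro group alone. The cis relation is wanted because it gives a cis-fused, conformationally mobile acetonide, so ring A can still place both arms axial for the later bridging.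

Step 6
Reactants: 13 ring-A nitro triol
Product: 14 ring-A nitro alcohol with cis-fused C13,C18-acetonide and free C3–OH
Conditions: 2,2-dimethoxypropane, PPTS (cat.), CH2Cl2, rt; MeOH quench
Reagents that add atoms: 2,2-dimethoxypropane, COC(C)(C)OC
Why: Acetal formation is selective for the cis-1,3-diol (six-membered 1,3-dioxane); the primary C3 hydroxyl stays free, which differentiates the two former esters without a selective reduction.

Step 7
Reactants: 15 propargyl alcohol
Product: 16 (E)-3-bromo-2-methylprop-2-en-1-ol
Conditions: AlMe3 (3 equiv), Cp2ZrCl2 (25 mol%), CH2Cl2, 0 °C → rt; then N-bromosuccinimide, −30 °C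
Reagents that add atoms: trimethylaluminium, C[Al](C)C; N-bromosuccinimide, O=C1CCC(=O)N1Br
Why: Negishi zirconium-catalysed carboalumination adds methyl and aluminium syn across the alkyne with methyl on the inner carbon (C8); bromination of the alkenylalane with retention should give the (E)-bromide, which fixes the C7=C8 geometry.

Step 8
Reactants: 16 (E)-3-bromo-2-methylprop-2-en-1-ol
Product: 17 (E)-3-bromo-2-methylprop-2-en-1-yl methyl carbonate
Conditions: ClCO2Me, pyridine, CH2Cl2, 0 °C
Reagents that add atoms: methyl chloroformate, COC(=O)Cl
Why: O-Acylation of a primary allylic alcohol; the carbonate is the leaving group for the base-free allylation.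

Step 9
Reactants: 14 ring-A nitro alcohol acetonide; 17 (E)-3-bromo-2-methylprop-2-en-1-yl methyl carbonate
Product: 18 C10-allylated nitro compound (14 with the (E)-3-bromo-2-methylallyl group on C10; C10 epimers)
Conditions: Pd(PPh3)4 (5 mol%), THF, rt
Reagents that add atoms: none
Why: Tsuji–Trost allylation of a nitronate: ionisation of the carbonate by zerovalent palladium releases methoxide, which deprotonates the nitroalkane, and the nitronate attacks the unsubstituted terminus C9 of the π-allyl complex, forming C9–C10. Allylic ionisation is much faster than insertion into an alkenyl C–Br bond at rt, and a second allylation is slowed by the branching at C11; the C10 epimers converge in step 10.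

Step 10
Reactants: 18 C10-allylated nitro compound
Product: 19 C10 ketone
Conditions: NaOMe, MeOH, 0 °C; then TiCl3 (aq), NH4OAc, 0 °C → rt
Reagents that add atoms: water, O
Why: Nef reaction in its reductive form: the nitronate is reduced by trivalent titanium to the imine, which hydrolyses in the acetate buffer. The near-neutral medium should spare the acetonide and the alkenyl bromide and avoid epimerisation at C11 and conjugation of the β,γ-alkene.

Step 11
Reactants: 19 C10 ketone
Product: 20 (10R)-carbinol (diol with free C3–OH)
Conditions: (S)-2-methyl-CBS-oxazaborolidine (0.5 equiv), catecholborane, toluene, −78 → −40 °C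
Reagents that add atoms: none
Why: Corey–Bakshi–Shibata reduction: the branched ring carbon C11 is the large group and the C9 methylene the small one, so the (S)-oxazaborolidine should deliver hydride to the face that gives (10R). The conditions are non-basic, so C11 is not epimerised; the free hydroxyl only consumes borane.

Step 12
Reactants: 20 (10R)-carbinol diol
Product: 21 (10R)-hydroxy aldehyde (C3 aldehyde)
Conditions: TEMPO (10 mol%), PhI(OAc)2, CH2Cl2, rt
Reagents that add atoms: none
Why: Oxoammonium oxidation is selective for the unhindered primary alcohol over the hindered secondary C10 carbinol.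

Step 13
Reactants: 21 (10R)-hydroxy aldehyde; 22 2-(triphenylphosphoranylidene)propanal
Product: 23 (3E)-enal (C3=C4 with the C4 methyl; C5 aldehyde)
Conditions: toluene, 80 °C
Reagents that add atoms: none
Why: Wittig olefination with a formyl-stabilised ylide should give the (E)-trisubstituted alkene C3=C4 and brings the C4 methyl and C5; the ylide is too weakly basic to disturb the rest.

Step 14
Reactants: 23 (3E)-enal; 24 methyltriphenylphosphonium bromide
Product: 25 (3E)-diene carbinol (C3=C4–C5=C6)
Conditions: 24 (2.5 equiv), KN(SiMe3)2, THF, 0 °C; then 23, −78 → 0 °C
Reagents that add atoms: none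
Why: Wittig methylenation of the enal forms C5=C6; the excess ylide covers the free hydroxyl, and the C3=C4 geometry is not touched.

Step 15
Reactants: 25 (3E)-diene carbinol
Product: 26 (10R)-acetate of the diene
Conditions: Ac2O, pyridine, DMAP (cat.), rt
Reagents that add atoms: acetic anhydride, CC(=O)OC(C)=O
Why: DMAP-catalysed acylation installs the acetate of the target with retention at C10; it is placed after the ylide step and before the boron chemistry.

Step 16
Reactants: 26 diene acetate
Product: 28 bicyclic (3E,7E)-diene with C10–OAc and C13,C18-acetonide, via alkylborane 27 (not isolated)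
Conditions: 9-BBN, THF, 0 °C → rt; then slow addition to Pd(dppf)Cl2 (10 mol%), AsPh3, K3PO4 (aq), DMF–THF, 60 °C (ca. 2 mM)
Reagents that add atoms: none
Why: 9-BBN should add to the terminal C5=C6 bond of the diene with boron on C6, the trisubstituted and the bromo-substituted alkenes being much slower. Intramolecular B-alkyl Suzuki–Miyaura coupling with the alkenyl bromide then forms C6–C7 with retention of the (E) geometry and closes the 12-membered ring, favoured by high dilution.

Step 17
Reactants: 28 bicyclic acetonide acetate
Product: 29 bicyclic C13,C18-diol acetate
Conditions: AcOH–H2O–THF, 45 °C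
Reagents that add atoms: none
Why: Acid hydrolysis of the acetonide; the trisubstituted alkenes and the acetate tolerate dilute acetic acid, and the step comes before any epoxide exists.

Step 18
Reactants: 29 bicyclic diol acetate
Product: 30 C18 mesylate (C13–OH free)
Conditions: MsCl (1.05 equiv), 2,4,6-collidine, CH2Cl2, −20 °C
Reagents that add atoms: methanesulfonyl chloride, CS(=O)(=O)Cl
Why: Sulfonylation with a hindered base at low temperature should select the primary hydroxyl over the secondary C13–OH.

Step 19
Reactants: 30 C18 mesylate
Product: 32 (3E,7E)-dienone with C10–OAc, C12=C18 and C13=O, via mesyloxy ketone 31 (not isolated)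
Conditions: Dess–Martin periodinane, NaHCO3, CH2Cl2, rt; then Et3N, rt
Reagents that add atoms: none
Why: Dess–Martin oxidation of the C13 carbinol gives a β-mesyloxy ketone, which loses methanesulfonate by E1cB elimination to the α-methylene ketone; C12 and C13 become sp2, so their temporary configurations vanish.

Step 20
Reactants: 32 (3E,7E)-dienone
Product: 33 CNP0339728.1, the (1R,3S,4S,7S,8S,10R,11R)-diepoxide
Conditions: mCPBA (2.2 equiv), NaHCO3, CH2Cl2, 0 °C
Reagents that add atoms: 3-chloroperoxybenzoic acid, OOC(=O)c1cccc(Cl)c1
Why: Prilezhaev epoxidation: the electron-rich trisubstituted alkenes react, the electron-poor enone does not, and syn addition keeps each epoxide trans. Each (E)-alkene should stand roughly perpendicular to the mean plane of the 12-membered ring with its inner face blocked. Attack on the outer faces of the conformer that holds both vinylic methyl groups on the face of H1 and H11 (opposite to C12–C14 of ring A) gives (3S,4S) and (7S,8S).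

## Compound list

1 | 3-hydroxy-2,2-dimethylpropanal | CC(C)(CO)C=O | starting material
2 | methyl (triphenylphosphoranylidene)acetate | COC(=O)C=P(c1ccccc1)(c1ccccc1)c1ccccc1 | starting material
3 | methyl (E)-5-hydroxy-4,4-dimethylpent-2-enoate | COC(=O)/C=C/C(C)(C)CO | intermediate
4 | methyl (E)-4,4-dimethyl-5-oxopent-2-enoate | COC(=O)/C=C/C(C)(C)C=O | intermediate
5 | nitromethane | C[N+](=O)[O-] | starting material
6 | methyl (E)-5-hydroxy-4,4-dimethyl-6-nitrohex-2-enoate (racemic) | COC(=O)/C=C/C(C)(C)C(O)C[N+](=O)[O-] | intermediate (not isolated)
7 | methyl (E)-4,4-dimethyl-5-(methylsulfonyloxy)-6-nitrohex-2-enoate (racemic) | COC(=O)/C=C/C(C)(C)C(OS(C)(=O)=O)C[N+](=O)[O-] | intermediate (not isolated)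
8 | methyl (2E,5E)-4,4-dimethyl-6-nitrohexa-2,5-dienoate | COC(=O)/C=C/C(C)(C)/C=C/[N+](=O)[O-] | intermediate
9 | methyl acetoacetate | COC(=O)CC(C)=O | starting material
10 | dimethyl (2E,5S)-6-acetyl-4,4-dimethyl-5-(nitromethyl)hept-2-enedioate (C6 epimers) | COC(=O)C(C(C)=O)[C@H](C[N+](=O)[O-])C(C)(C)/C=C/C(=O)OC | intermediate (not isolated)
11 | methyl (1S,4S,6S)-4-(2-methoxy-2-oxoethyl)-5,5-dimethyl-6-(nitromethyl)-2-oxocyclohexane-1-carboxylate | COC(=O)[C@@H]1C(=O)C[C@@H](CC(=O)OC)C(C)(C)[C@H]1C[N+](=O)[O-] | intermediate
12 | methyl (1S,2R,4S,6S)-2-hydroxy-4-(2-methoxy-2-oxoethyl)-5,5-dimethyl-6-(nitromethyl)cyclohexane-1-carboxylate | COC(=O)[C@@H]1[C@H](O)C[C@@H](CC(=O)OC)C(C)(C)[C@H]1C[N+](=O)[O-] | intermediate (not isolated)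
13 | ring-A nitro triol (C13–OH, C18H2OH, C1–CH2CH2OH, C11–CH2NO2; configuration as in 12) | OC[C@@H]1[C@H](O)C[C@@H](CCO)C(C)(C)[C@H]1C[N+](=O)[O-] | intermediate
14 | ring-A nitro alcohol, cis-fused C13,C18-isopropylidene acetal, free C3–OH | CC1(C)OC[C@@H]2[C@H](O1)C[C@@H](CCO)C(C)(C)[C@H]2C[N+](=O)[O-] | intermediate
15 | propargyl alcohol | C#CCO | starting material
16 | (E)-3-bromo-2-methylprop-2-en-1-ol | OC/C(C)=C/Br | intermediate
17 | (E)-3-bromo-2-methylprop-2-en-1-yl methyl carbonate | COC(=O)OC/C(C)=C/Br | intermediate
18 | 14 carrying the (E)-3-bromo-2-methylallyl group on C10 (secondary nitro, C10 epimers) | CC1(C)OC[C@@H]2[C@H](O1)C[C@@H](CCO)C(C)(C)[C@H]2C(C/C(C)=C/Br)[N+](=O)[O-] | intermediate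
19 | C10 ketone (C10(=O)–C9H2–C8(Me)=C7HBr, E) | CC1(C)OC[C@@H]2[C@H](O1)C[C@@H](CCO)C(C)(C)[C@H]2C(=O)C/C(C)=C/Br | intermediate
20 | (10R)-carbinol with free C3–OH | CC1(C)OC[C@@H]2[C@H](O1)C[C@@H](CCO)C(C)(C)[C@H]2[C@H](O)C/C(C)=C/Br | intermediate
21 | (10R)-hydroxy C3 aldehyde | CC1(C)OC[C@@H]2[C@H](O1)C[C@@H](CC=O)C(C)(C)[C@H]2[C@H](O)C/C(C)=C/Br | intermediate
22 | 2-(triphenylphosphoranylidene)propanal | CC(C=O)=P(c1ccccc1)(c1ccccc1)c1ccccc1 | starting material
23 | (3E)-enal (C2–C3H=C4(Me)–C5HO), (10R)-carbinol | CC1(C)OC[C@@H]2[C@H](O1)C[C@@H](C/C=C(\C)C=O)C(C)(C)[C@H]2[C@H](O)C/C(C)=C/Br | intermediate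
24 | methyltriphenylphosphonium bromide | C[P+](c1ccccc1)(c1ccccc1)c1ccccc1.[Br-] | starting material
25 | (3E)-diene (C3=C4(Me)–C5H=C6H2), (10R)-carbinol | CC1(C)OC[C@@H]2[C@H](O1)C[C@@H](C/C=C(\C)C=C)C(C)(C)[C@H]2[C@H](O)C/C(C)=C/Br | intermediate
26 | (10R)-acetate of 25 | CC1(C)OC[C@@H]2[C@H](O1)C[C@@H](C/C=C(\C)C=C)C(C)(C)[C@H]2[C@H](OC(C)=O)C/C(C)=C/Br | intermediate
27 | C6 B-alkyl-9-borabicyclo[3.3.1]nonane of 26 | CC1(C)OC[C@@H]2[C@H](O1)C[C@@H](C/C=C(\C)CCB3C4CCCC3CCC4)C(C)(C)[C@H]2[C@H](OC(C)=O)C/C(C)=C/Br | intermediate (not isolated)
28 | bicyclo[9.3.1] (3E,7E)-diene, C10–OAc, C13,C18-isopropylidene acetal | CC1(C)OC[C@@H]2[C@H](O1)C[C@H]3C/C=C(C)/CC/C=C(C)/C[C@@H](OC(C)=O)[C@@H]2C3(C)C | intermediate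
29 | bicyclic (3E,7E)-diene, C10–OAc, C13–OH, C18–OH | OC[C@@H]1[C@H](O)C[C@H]2C/C=C(C)/CC/C=C(C)/C[C@@H](OC(C)=O)[C@@H]1C2(C)C | intermediate
30 | C18 methanesulfonate of 29 | CS(=O)(=O)OC[C@@H]1[C@H](O)C[C@H]2C/C=C(C)/CC/C=C(C)/C[C@@H](OC(C)=O)[C@@H]1C2(C)C | intermediate
31 | 13-oxo C18 methanesulfonate | CS(=O)(=O)OC[C@@H]1C(=O)C[C@H]2C/C=C(C)/CC/C=C(C)/C[C@@H](OC(C)=O)[C@@H]1C2(C)C | intermediate (not isolated)
32 | (3E,7E)-dienone: 10-acetoxy-12(18)-methylene-13-oxo bicycle | C=C1C(=O)C[C@H]2C/C=C(C)/CC/C=C(C)/C[C@@H](OC(C)=O)[C@@H]1C2(C)C | intermediate
33 | CNP0339728.1, (1R,3S,4S,7S,8S,10R,11R) | C=C1C(=O)C[C@H]2C[C@@H]3O[C@@]3(C)CC[C@@H]3O[C@@]3(C)C[C@@H](OC(C)=O)[C@@H]1C2(C)C | target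

## Step count and least certain steps

Total step count: 20. Longest linear sequence: 18 steps (steps 1–6 and 9–20); steps 7 and 8 are the side branch.

Step 4 (key step). Most likely to go wrong: slow first addition because C15 shields C11; in the second stage, incomplete third deprotonation, intermolecular conjugate addition between polyanions, or closure through a chelated arrangement that leaves the arms trans. The fallback sets out from 10, isolated after stage one. Trimethyl orthoformate in MeOH with catalytic H2SO4 should give the enol methyl ether F1, which blocks C12 and leaves C14–H as the only acidic C–H apart from C10–H. LiN(iPr)2 (2.2 equiv, THF, −78 → 0 °C) would then close ring A through the γ-anion of the vinylogous ester (known γ-deprotonation of β-alkoxy enoates) to the cyclic β-methoxy enoate F2. Aqueous HCl in THF hydrolyses the enol ether, and the route is rejoined at 11.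

Step 9. Most likely to go wrong: a second allylation of the nitronate, loss of the (E)-bromoalkene geometry by η3–η1–η3 isomerisation of the allyl complex, or insertion of zerovalent palladium into the C–Br bond. The fallback is palladium-free and sets out from 14 and 16. PBr3 (Et2O, 0 °C) turns 16 into (E)-1,3-dibromo-2-methylprop-1-ene F3. Compound 14 is deprotonated three times (n-BuLi, THF–HMPA, −90 °C: the alkoxide and the α,α-doubly deprotonated nitro group), and this carbanion is C-alkylated by the allylic bromide of F3 (known C-alkylation of doubly deprotonated nitroalkanes). Protonation comes back to the route at 18.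

Step 16. Most likely to go wrong: protodeboronation, β-hydride loss or oligomerisation outrunning a slow transmetalation at high dilution, and partial hydrolysis of the acetate by aqueous base. The fallback sets out from 26 and is base-free. Hydroboration with 9-BBN and oxidation with NaBO3·4H2O should give the primary C6 alcohol F4; I2, PPh3 and imidazole give the iodide F5; Zn dust with LiCl in THF inserts to the alkylzinc iodide F6. Slow addition of the zinc reagent to Pd(PPh3)4 in THF–DMF at 50 °C closes C6–C7 by an intramolecular Negishi coupling and comes back to the route at 28.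

Step 20. Most likely to go wrong: attack on the wrong face of one alkene if the ring populates a second conformer, or Baeyer–Villiger oxidation of the ketone. The fallback moves the epoxidation ahead of the enone and adds reagent control; it sets out from 29. Shi epoxidation with the enantiomer of the fructose-derived ketone (KHSO5, K2CO3 buffer, MeCN–dimethoxymethane–H2O, 0 °C), which by the spiro transition-state model gives (S,S)-epoxides from (E)-trisubstituted alkenes of this pattern, should give the diepoxy diol F7. MsCl and 2,4,6-collidine give the primary mesylate F8. Dess–Martin periodinane followed by Et3N passes through the mesyloxy ketone F9 and comes back to the route at 33.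

## Further compounds

F1 | step 4 | dimethyl (2E,5R)-6-[(E)-1-methoxyethylidene]-4,4-dimethyl-5-(nitromethyl)hept-2-enedioate (enol methyl ether of 10) | COC(=O)/C(=C(\C)OC)[C@H](C[N+](=O)[O-])C(C)(C)/C=C/C(=O)OC
F2 | step 4 | methyl 2-methoxy-4-(2-methoxy-2-oxoethyl)-5,5-dimethyl-6-(nitromethyl)cyclohex-1-ene-1-carboxylate (C1, C11 as in 11) | COC(=O)C1=C(OC)C[C@@H](CC(=O)OC)C(C)(C)[C@H]1C[N+](=O)[O-]
F3 | step 9 | (E)-1,3-dibromo-2-methylprop-1-ene | BrC/C(C)=C/Br
F4 | step 16 | primary C6 alcohol from 26 | CC1(C)OC[C@@H]2[C@H](O1)C[C@@H](C/C=C(\C)CCO)C(C)(C)[C@H]2[C@H](OC(C)=O)C/C(C)=C/Br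
F5 | step 16 | primary C6 iodide | CC1(C)OC[C@@H]2[C@H](O1)C[C@@H](C/C=C(\C)CCI)C(C)(C)[C@H]2[C@H](OC(C)=O)C/C(C)=C/Br
F6 | step 16 | C6 alkylzinc iodide | CC1(C)OC[C@@H]2[C@H](O1)C[C@@H](C/C=C(\C)CC[Zn]I)C(C)(C)[C@H]2[C@H](OC(C)=O)C/C(C)=C/Br
F7 | step 20 | (3S,4S,7S,8S)-diepoxy C13,C18-diol acetate | OC[C@@H]1[C@H](O)C[C@H]2C[C@@H]3O[C@@]3(C)CC[C@@H]3O[C@@]3(C)C[C@@H](OC(C)=O)[C@@H]1C2(C)C
F8 | step 20 | diepoxy C18 methanesulfonate | CS(=O)(=O)OC[C@@H]1[C@H](O)C[C@H]2C[C@@H]3O[C@@]3(C)CC[C@@H]3O[C@@]3(C)C[C@@H](OC(C)=O)[C@@H]1C2(C)C
F9 | step 20 | diepoxy 13-oxo C18 methanesulfonate | CS(=O)(=O)OC[C@@H]1C(=O)C[C@H]2C[C@@H]3O[C@@]3(C)CC[C@@H]3O[C@@]3(C)C[C@@H](OC(C)=O)[C@@H]1C2(C)C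
A1 | alternative 1 | bicyclic homoallylic alcohol (C10–OH, C12=C18, C13–OTBS, 3E,7E) | C=C1[C@@H](O[Si](C)(C)C(C)(C)C)C[C@H]2C/C=C(C)/CC/C=C(C)/C[C@@H](O)[C@@H]1C2(C)C
A2 | alternative 1 | open-chain allylstannane aldehyde (C11=C12 ring alkene, C18–SnBu3, C13–OTBS, (3E,7E)-chain ending in the C10 aldehyde) | CCCC[Sn](CCCC)(CCCC)CC1=CC(C)(C)[C@H](C/C=C(\C)CC/C=C(\C)CC=O)C[C@@H]1O[Si](C)(C)C(C)(C)C
A3 | alternative 2 | bicyclic mono-epoxide ((E)-C3=C4, C7–C8 epoxide, C10–OAc, C12–CH2OPMB, C13–OTBS) | COc1ccc(COC[C@@H]2[C@@H](O[Si](C)(C)C(C)(C)C)C[C@H]3C/C=C(C)/CC[C@@H]4O[C@@]4(C)C[C@@H](OC(C)=O)[C@@H]2C3(C)C)cc1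
A4 | alternative 2 | open-chain alkene iodide (exocyclic C1=C2, (E)-C3 iodide, C7–C8 epoxide, C10–OAc, C12–CH2OPMB, C13–OTBS) | COc1ccc(COC[C@@H]2[C@@H](O[Si](C)(C)C(C)(C)C)CC(=C)C(C)(C)[C@H]2[C@H](OC(C)=O)C[C@]2(C)O[C@H]2CC/C(C)=C/I)cc1
A5 | alternative 3 | bicyclic cycloalkyne (C7≡C8, C3–C4 epoxide, C10–OAc, C13–OTBS, C12=C18) | C=C1[C@@H](O[Si](C)(C)C(C)(C)C)C[C@H]2C[C@@H]3O[C@@]3(C)CCC#CC[C@@H](OC(C)=O)[C@@H]1C2(C)C
A6 | alternative 3 | open-chain diyne (two methyl-capped alkynes at C7 and C8, C3–C4 epoxide, C10–OAc, C13–OTBS, C12=C18) | C=C1[C@@H](O[Si](C)(C)C(C)(C)C)C[C@@H](C[C@@H]2O[C@@]2(C)CCC#CC)C(C)(C)[C@H]1[C@H](OC(C)=O)CC#CC
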